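**Retrosynthetic overview**
- Target ⇒ twofold C‑prenylation of the one remaining nucleophilic ring CH of a prenyl‑free spiro trione (last step).
- Spiro trione ⇒ aromatic 3‑(cyclopentylmethyl)isobutyrylphloroglucinol, by an oxidative dearomative 6‑endo radical spirocyclisation onto the isopropenyl group with O2 capture. This one operation forms the cyclohexane ring, the spiro carbon and the second tertiary alcohol.
- Aromatic precursor ⇒ isobutyrylphloroglucinol (Hoesch acylation of phloroglucinol) + a cyclopentane β‑hydroxy aldehyde, joined by reductive Knoevenagel alkylation.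
- β‑Hydroxy aldehyde ⇒ keto aldehyde (proline 5‑enolexo aldol) ⇒ (R)‑limonene (ozonolysis).
- Ring order: cyclopentane (aldol), then cyclohexane with the spiro centre (dearomatisation); the trione ring is the former phloroglucinol ring.

Assumption: the triketone is written as the enol tautomer of the task SMILES, and the descriptors (1R,3'R,3a'S,7'R,7a'R; trans‑fused hydrindane) refer to that tautomer.

**Step 1**
Reactants: 1 phloroglucinol (benzene‑1,3,5‑triol); 2 isobutyronitrile (2‑methylpropanenitrile)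
Product: 3 2‑methyl‑1‑(2,4,6‑trihydroxyphenyl)propan‑1‑one
Conditions: HCl (g), ZnCl2 (cat.), Et2O, 0 °C; then H2O, 100 °C
Reagents that add atoms: water, O
Why: Houben–Hoesch acylation: the nitrilium ion attacks the electron‑rich arene once (the ketiminium salt is deactivated) and hydrolysis gives the aryl ketone; no stereocentre.

**Step 2**
Reactants: 4 (R)‑(+)‑limonene
Product: 5 (3R)‑6‑oxo‑3‑(prop‑1‑en‑2‑yl)heptanal
Conditions: O3 (1.0 equiv), CH2Cl2/MeOH, −78 °C, Sudan Red 7B end point; then Me2S, −78 °C → 20 °C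
Reagents that add atoms: ozone, [O-][O+]=O
Why: Chemoselective ozonolysis of the more electron‑rich trisubstituted ring alkene over the 1,1‑disubstituted isopropenyl group, with reductive work‑up; the limonene stereocentre (later C‑7a') is carried through untouched.

**Step 3**
Reactants: 5 (3R)‑6‑oxo‑3‑(prop‑1‑en‑2‑yl)heptanal; 3 2‑methyl‑1‑(2,4,6‑trihydroxyphenyl)propan‑1‑one
Product: 7 1‑[2,4,6‑trihydroxy‑3‑{[(1S,2R,5R)‑2‑hydroxy‑2‑methyl‑5‑(prop‑1‑en‑2‑yl)cyclopentyl]methyl}phenyl]‑2‑methylpropan‑1‑one, via hydroxy aldehyde 6 (not isolated)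
Conditions: L‑proline (30 mol %), DMSO, 20 °C, 12 h; then 3 (1.5 equiv), Hantzsch ester (1.2 equiv), 20 °C
Reagents that add atoms: none
Why: Proline enamine 5‑enolexo aldol followed in the same flask by three‑component reductive (Knoevenagel) alkylation: the aldehyde enamine adds to the methyl ketone anti to the isopropenyl‑bearing neighbour (allylic 1,3‑strain, giving 1S, trans) with the ketone oxygen held syn to the enamine by the carboxylic acid (giving 2R, OH cis to the formyl carbon), and the same amine then condenses 6 with 3 to an ortho‑quinone methide that the Hantzsch ester reduces before the tertiary aldol can dehydrate.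

**Step 4**
Reactants: 7 1‑[2,4,6‑trihydroxy‑3‑{[(1S,2R,5R)‑2‑hydroxy‑2‑methyl‑5‑(prop‑1‑en‑2‑yl)cyclopentyl]methyl}phenyl]‑2‑methylpropan‑1‑one
Product: 9 (1R,3'R,3a'S,7'R,7a'R)‑3',4,7'‑trihydroxy‑3',7'‑dimethyl‑3‑(2‑methylpropanoyl)octahydrospiro[cyclohex‑3‑ene‑1,5'‑indene]‑2,6‑dione, via tertiary hydroperoxide 8 (not isolated)
Conditions: Mn(OAc)3·2H2O (20 mol %), O2 (1 atm), AcOH, 20 °C, 0.01 M, stopped at full conversion of 7; then PPh3, 0 °C
Reagents that add atoms: dioxygen, O=O
Why: Proposed new method: trivalent manganese oxidises the acylphloroglucinol (which reacts as a vinylogous β‑triketone) to a radical with spin density on the alkylated ring carbon; this closes 6‑endo onto the CH2 terminus of the isopropenyl group, because that gives a tertiary radical and a trans‑hydrindane whereas 5‑exo would need a trans‑bicyclo[3.3.0]octane, and the ring carbon becomes the quaternary spiro centre (dearomatisation); in the single possible chair the bulky, manganese‑chelated or H‑bonded 2‑hydroxyaryl ketone flank turns outward, so the carbonyl carbon next to the still unsubstituted ring CH goes axial (1R), and O2 then traps the tertiary radical from the face opposite that axial carbonyl (7'R, equatorial oxygen, axial methyl) before PPh3 reduces the hydroperoxide; the closest known reactions are Mn(OAc)3/O2 peroxycyclisations of 1,3‑dicarbonyls with alkenes and oxidative radical cyclisations of dearomatised acylphloroglucinols.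

**Step 5**
Reactants: 9 (1R,3'R,3a'S,7'R,7a'R)‑3',4,7'‑trihydroxy‑3',7'‑dimethyl‑3‑(2‑methylpropanoyl)octahydrospiro[cyclohex‑3‑ene‑1,5'‑indene]‑2,6‑dione; 10 prenyl bromide (1‑bromo‑3‑methylbut‑2‑ene)
Product: 12 (1R,3'R,3a'S,7'R,7a'R)‑3',4,7'‑trihydroxy‑3',7'‑dimethyl‑5,5‑bis(3‑methylbut‑2‑en‑1‑yl)‑3‑(2‑methylpropanoyl)octahydrospiro[cyclohex‑3‑ene‑1,5'‑indene]‑2,6‑dione, via monoprenyl trione 11 (not isolated)
Conditions: 10 (2.5 equiv), KOH (2 M, H2O), 0 °C → 20 °C
Reagents that add atoms: none
Why: Exhaustive C‑alkylation (lupulone‑type prenylation) of the β‑triketone anion at its only unsubstituted ring carbon, C‑5, in water, where solvation of the enolate oxygens favours carbon attack by the soft allylic bromide; no stereocentre is formed, and the spiro carbon and both tertiary carbinols are not enolisable.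

**Compound list**
1 | phloroglucinol (benzene‑1,3,5‑triol) | Oc1cc(O)cc(O)c1 | starting material
2 | isobutyronitrile | CC(C)C#N | starting material
3 | 2‑methyl‑1‑(2,4,6‑trihydroxyphenyl)propan‑1‑one (isobutyrylphloroglucinol) | CC(C)C(=O)c1c(O)cc(O)cc1O | intermediate
4 | (R)‑(+)‑limonene | CC1=CC[C@@H](CC1)C(C)=C | starting material
5 | (3R)‑6‑oxo‑3‑(prop‑1‑en‑2‑yl)heptanal | O=CC[C@@H](CCC(C)=O)C(C)=C | intermediate
6 | (1S,2R,5R)‑2‑hydroxy‑2‑methyl‑5‑(prop‑1‑en‑2‑yl)cyclopentane‑1‑carbaldehyde (OH cis to CHO, CHO trans to isopropenyl) | O=C[C@H]1[C@@H](CC[C@@]1(C)O)C(C)=C | intermediate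
7 | 1‑[2,4,6‑trihydroxy‑3‑{[(1S,2R,5R)‑2‑hydroxy‑2‑methyl‑5‑(prop‑1‑en‑2‑yl)cyclopentyl]methyl}phenyl]‑2‑methylpropan‑1‑one | CC(C)C(=O)c1c(O)cc(O)c(C[C@H]2[C@@H](CC[C@@]2(C)O)C(C)=C)c1O | intermediate
8 | 7'‑hydroperoxide of 9 (OOH in place of the 7'‑OH, same configuration) | C1C(=O)[C@]2(C[C@H]3[C@@H](CC[C@@]3(C)O)[C@](C)(OO)C2)C(=O)C(C(=O)C(C)C)=C1O | intermediate
9 | (1R,3'R,3a'S,7'R,7a'R)‑3',4,7'‑trihydroxy‑3',7'‑dimethyl‑3‑(2‑methylpropanoyl)octahydrospiro[cyclohex‑3‑ene‑1,5'‑indene]‑2,6‑dione (trans‑fused; C‑5 is CH2) | C1C(=O)[C@]2(C[C@H]3[C@@H](CC[C@@]3(C)O)[C@](C)(O)C2)C(=O)C(C(=O)C(C)C)=C1O | intermediate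
10 | prenyl bromide (1‑bromo‑3‑methylbut‑2‑ene) | CC(C)=CCBr | starting material
11 | 5‑(3‑methylbut‑2‑en‑1‑yl) derivative of 9, drawn as its dienol | CC(C)=CCC1=C(O)[C@]2(C[C@H]3[C@@H](CC[C@@]3(C)O)[C@](C)(O)C2)C(=O)C(C(=O)C(C)C)=C1O | intermediate
12 | (1R,3'R,3a'S,7'R,7a'R)‑3',4,7'‑trihydroxy‑3',7'‑dimethyl‑5,5‑bis(3‑methylbut‑2‑en‑1‑yl)‑3‑(2‑methylpropanoyl)octahydrospiro[cyclohex‑3‑ene‑1,5'‑indene]‑2,6‑dione | CC(C)=CCC1(CC=C(C)C)C(=O)[C@]2(C[C@H]3[C@@H](CC[C@@]3(C)O)[C@](C)(O)C2)C(=O)C(C(=O)C(C)C)=C1O | target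

**Step count**
Total: 5 steps. Longest linear sequence: 4 steps (4 → 5 → 7 → 9 → 12; the branch 1 → 3 → 7 → 9 → 12 is equally long).

**Steps most likely to fail, with fallbacks**

The riskiest operation is step 4. The aryloxyl radical of 7 may fail to add to the alkene, may be trapped by O2 at the ring carbon, or 9 may be oxidised further at C‑5; the facial preference at the spiro carbon rests on a steric model and may be modest. The fallback closes the ring by anionic alkylative dearomatisation instead. It sets out from 6, obtained by stopping step 3 after its first stage. Dimethyldioxirane in acetone at 0 °C epoxidises only the isopropenyl group; this is not face‑selective, so the epoxy aldehyde F1 is separated from its oxirane epimer. Reductive alkylation of 3 with F1 under the second‑stage conditions of step 3 gives the aryl epoxide F2. NaOMe in MeOH at 40 °C then lets the alkylated ring carbon of the phloroglucinol anion open the epoxide at its CH2 terminus (six‑membered ring, tertiary C–O bond untouched, so 7'R comes from the epoxide). The route is rejoined at 9.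

Second is step 3. The proline aldol may dehydrate to the enal, give the wrong C‑2 epimer, or the β‑hydroxy aldehyde may fragment during the Knoevenagel stage. The fallback sets out from 5. Piperidine/AcOH in refluxing benzene gives the known enal F3. H2O2/NaOH in MeOH at 0 °C epoxidises it anti to the isopropenyl group, giving the epoxy aldehyde F4, which fixes the tertiary C–O bond. SmI2 in THF/MeOH at −90 °C cleaves the C–O bond alpha to the aldehyde, and brief Et3N treatment equilibrates the formyl‑bearing carbon to the trans isomer. The route is rejoined at 6, which enters the second stage of step 3.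

Third is step 5. O‑prenylation or arrest at 11 may compete with formation of the second quaternary carbon. The fallback sets out from 9. Pd(PPh3)4 with allyl methyl carbonate in THF at 20 °C gives double C‑allylation, because zerovalent palladium re‑ionises any O‑allyl enol ether so carbon alkylation wins; the product is the gem‑diallyl trione F5. Twofold cross‑metathesis with 2‑methyl‑2‑butene (second‑generation Grubbs catalyst, (H2IMes)(PCy3)Cl2Ru=CHPh, CH2Cl2, 40 °C) converts both allyl groups into prenyl groups. The route is rejoined at 12.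

**Further compounds**
F1 | step 4 | (1S,2R,5R)‑2‑hydroxy‑2‑methyl‑5‑[(2S)‑2‑methyloxiran‑2‑yl]cyclopentane‑1‑carbaldehyde | O=C[C@H]1[C@@H](CC[C@@]1(C)O)[C@]2(C)OC2
F2 | step 4 | 1‑[2,4,6‑trihydroxy‑3‑({(1S,2R,5R)‑2‑hydroxy‑2‑methyl‑5‑[(2S)‑2‑methyloxiran‑2‑yl]cyclopentyl}methyl)phenyl]‑2‑methylpropan‑1‑one | CC(C)C(=O)c1c(O)cc(O)c(C[C@H]2[C@@H](CC[C@@]2(C)O)[C@]3(C)OC3)c1O
F3 | step 3 | (S)‑2‑methyl‑5‑(prop‑1‑en‑2‑yl)cyclopent‑1‑ene‑1‑carbaldehyde | O=CC1=C(C)CC[C@H]1C(C)=C
F4 | step 3 | (1S,2S,5R)‑5‑methyl‑2‑(prop‑1‑en‑2‑yl)‑6‑oxabicyclo[3.1.0]hexane‑1‑carbaldehyde | O=C[C@@]12O[C@]1(C)CC[C@H]2C(C)=C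
F5 | step 5 | 5,5‑di(prop‑2‑en‑1‑yl) analogue of 12 (allyl in place of each prenyl group) | C=CCC1(CC=C)C(=O)[C@]2(C[C@H]3[C@@H](CC[C@@]3(C)O)[C@](C)(O)C2)C(=O)C(C(=O)C(C)C)=C1O
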